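The oxane ring is disconnected at C3–C4, the one ring bond that lies between two unbranched carbons, C3 (CHBr) and C4 (CH2), which are flanked by the quaternary carbons C2 and C6 on the ring oxygen. Ring-closing metathesis of a diene ether joins C3 to C4, and a ruthenium hydride formed in the same flask moves the new double bond to C2=C3, so one operation turns an acyclic ether (C6 carbinol carrying an allyl group and an O-bound but-3-en-2-yl group) into the cyclic methyl enol ether. Its axial C6 alkyne then directs bromine to C3, AlMe3 adds the second C2 methyl, and a Suzuki coupling with a limonene-derived alkenylboronate completes the diene.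

Key step: step 4

Locants used below: oxane O1, C2 (CMe2), C3 (CHBr), C4, C5, C6 (carbon bearing methyl and the dienyl chain); the cyclohexane keeps limonene-type locants in the names.

Assumption: in the diol-catalysed allylboration of ynone 1 the alkynyl group is taken to play the role of the aryl group of aryl methyl ketones, so (S)-3,3′-Br2-BINOL is written for the (R)-carbinol; the antipodal diol is used if the sense of induction proves opposite.

Step 1
Reactants: 1 4-(trimethylsilyl)but-3-yn-2-one; 2 allyldiisopropoxyborane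
Product: 3 (R)-3-methyl-1-(trimethylsilyl)hex-5-en-1-yn-3-ol
Conditions: (S)-3,3′-Br2-BINOL (15 mol%), PhCF3/toluene 3:1, −35 °C; aqueous work-up
Reagents that add atoms: none
Why: Diol-catalysed asymmetric allylboration of a ketone (closed six-membered transition state on the mixed BINOL boronate) should add allyl to one face of the ynone, the slim alkynyl group being differentiated from methyl, which sets the C6 carbinol centre (R) under catalyst control.

Step 2
Reactants: 4 but-3-en-2-ol (racemic)
Product: 5 but-3-en-2-yl methyl carbonate (racemic)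
Conditions: ClCO2Me, pyridine, CH2Cl2, 0 °C
Reagents that add atoms: methyl chloroformate COC(=O)Cl
Why: Acylation of a secondary allylic alcohol with a chloroformate gives the branched carbonate needed for allylic substitution, and its stereocentre is irrelevant because it is erased in step 4.

Step 3
Reactants: 3 (R)-3-methyl-1-(trimethylsilyl)hex-5-en-1-yn-3-ol; 5 but-3-en-2-yl methyl carbonate
Product: 6 {(3R)-3-[(but-3-en-2-yl)oxy]-3-methylhex-5-en-1-yn-1-yl}trimethylsilane (both epimers at the O-bound methine)
Conditions: LiN(SiMe3)2, THF, −10 °C; CuI; then RhCl(PPh3)3 (10 mol%), P(OMe)3 (40 mol%), 5 (excess), 0 °C to rt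
Reagents that add atoms: none
Why: Rhodium-catalysed allylic etherification, in which the rhodium enyl formed from the branched carbonate keeps its connectivity and is attacked at the oxygenated carbon by the copper alkoxide of 3 (a variant that accepts tertiary alkoxides), should give the hindered tertiary–secondary ether with the C6 centre untouched.

Step 4
Reactants: 6 {(3R)-3-[(but-3-en-2-yl)oxy]-3-methylhex-5-en-1-yn-1-yl}trimethylsilane
Product: 8 {[(2R)-2,6-dimethyl-3,4-dihydro-2H-pyran-2-yl]ethynyl}trimethylsilane, via 3,6-dihydro-2H-pyran 7 (not isolated)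
Conditions: second-generation Grubbs catalyst (3 mol%), toluene (0.01 M), 40 °C; then ethyl vinyl ether, 110 °C
Reagents that add atoms: none
Why: The ruthenium alkylidene loads on the allyl terminus, adds across the O-bound vinyl group and expels ethylene through ruthenacyclobutanes ([2+2]/retro-[2+2]), which joins C3 to C4 as a double bond; this is ordinary ring-closing metathesis of a 1,7-diene ether, closing the six-membered oxacycle between the two vinylic CH carbons. Heating the spent catalyst with ethyl vinyl ether converts it into a ruthenium hydride, which moves the C3=C4 bond to C2=C3 by hydrometalation and β-hydride elimination, the known metathesis–isomerisation tandem to cyclic enol ethers. No stereocentre is created: the C2 methine (both epimers) becomes sp2 and the quaternary C6 centre is not involved. The step needs alkene-over-alkyne chemoselectivity, secured by the trimethylsilyl cap that keeps the alkyne out of enyne metathesis, and migration of the double bond towards oxygen, secured because the O-conjugated trisubstituted enol ether is the thermodynamic sink while quaternary C6 stops migration on the other side.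

Step 5
Reactants: 8 {[(2R)-2,6-dimethyl-3,4-dihydro-2H-pyran-2-yl]ethynyl}trimethylsilane
Product: 9 {[(2R,5S,6S)-5-bromo-6-methoxy-2,6-dimethyloxan-2-yl]ethynyl}trimethylsilane (Br and OMe trans-diaxial, Br trans to the alkyne)
Conditions: NBS, MeOH, NaHCO3, CH2Cl2, −78 °C
Reagents that add atoms: N-bromosuccinimide O=C1CCC(=O)N1Br; methanol CO
Why: Bromomethoxylation of an enol ether (bromination at C3, anti capture of the C2 oxocarbenium ion by methanol) should set C3 by ring control, because in the reactive half-chair the rod-like silylethynyl group is axial at C6 and the C6 methyl equatorial, so chair-like trans-diaxial addition places bromine on the face opposite the alkyne, the alternative requiring the C6 methyl to be syn-axial to the incoming methoxy group.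

Step 6
Reactants: 9 {[(2R,5S,6S)-5-bromo-6-methoxy-2,6-dimethyloxan-2-yl]ethynyl}trimethylsilane
Product: 10 {[(2R,5S)-5-bromo-2,6,6-trimethyloxan-2-yl]ethynyl}trimethylsilane
Conditions: AlMe3 (4 equiv), CH2Cl2, −78 to 0 °C
Reagents that add atoms: trimethylaluminium C[Al](C)C
Why: Lewis-acid substitution of a tertiary methyl ketal by AlMe3 (C-glycosylation type), in which ionisation of the axial methoxy group anti to the C3–Br bond gives a bromine-bridged oxocarbenium ion that takes up methyl at C2, should create the gem-dimethyl carbon without touching the C3 or C6 configuration.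

Step 7
Reactants: 10 {[(2R,5S)-5-bromo-2,6,6-trimethyloxan-2-yl]ethynyl}trimethylsilane
Product: 11 (3S,6R)-3-bromo-6-ethynyl-2,2,6-trimethyloxane
Conditions: K2CO3 (cat.), MeOH, rt
Reagents that add atoms: none
Why: Base-catalysed methanolysis of the alkynyl C–Si bond frees the terminal alkyne, the hindered secondary bromide and the ether being inert to K2CO3 in methanol.

Step 8
Reactants: 11 (3S,6R)-3-bromo-6-ethynyl-2,2,6-trimethyloxane
Product: 13 (3S,6R)-3-bromo-6-[(E)-2-iodoethenyl]-2,2,6-trimethyloxane, via alkenylzirconocene 12 (not isolated)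
Conditions: Cp2Zr(H)Cl (1.3 equiv), THF, rt, dark; then I2, 0 °C
Reagents that add atoms: iodine II
Why: Hydrozirconation of a terminal alkyne is a syn, anti-Markovnikov addition that places zirconium on the terminal carbon, and iodinolysis of the C–Zr bond with retention should give the (E)-vinyl iodide.

Step 9
Reactants: 14 (S)-(−)-limonene
Product: 16 (1R,2R,4S)-1-methyl-4-(prop-1-en-2-yl)cyclohexane-1,2-diol, via limonene 1,2-oxide 15 (not isolated)
Conditions: mCPBA, NaHCO3, CH2Cl2, 0 °C; then 0.1 M H2SO4, THF/H2O, 0 °C to rt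
Reagents that add atoms: m-chloroperoxybenzoic acid OOC(=O)c1cccc(Cl)c1; water O
Why: Peracid epoxidation is selective for the electron-rich trisubstituted ring alkene, and acid-catalysed hydrolysis opens both epoxide epimers in the trans-diaxial sense (water at C1 of one, at C2 of the other), which should converge on the diol with the tertiary OH cis and the secondary OH trans to the isopropenyl group.

Step 10
Reactants: 16 (1R,2R,4S)-1-methyl-4-(prop-1-en-2-yl)cyclohexane-1,2-diol
Product: 18 (1R,2R,5S)-2-methyl-5-(prop-1-en-2-yl)-2-[(trimethylsilyl)oxy]cyclohexan-1-ol, via bis(trimethylsilyl) ether 17 (not isolated)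
Conditions: TMSOTf (2.4 equiv), Et3N, CH2Cl2, 0 °C; then K2CO3 (cat.), MeOH, −10 °C
Reagents that add atoms: trimethylsilyl triflate C[Si](C)(C)OS(=O)(=O)C(F)(F)F
Why: Exhaustive silylation followed by selective methanolysis of the less hindered secondary O–Si bond leaves only the tertiary hydroxyl masked, which is needed because a free trans-diaxial hydroxyl would close to the epoxide in step 11.

Step 11
Reactants: 18 (1R,2R,5S)-2-methyl-5-(prop-1-en-2-yl)-2-[(trimethylsilyl)oxy]cyclohexan-1-ol
Product: 20 {[(1R,2S,4S)-2-bromo-1-methyl-4-(prop-1-en-2-yl)cyclohexyl]oxy}trimethylsilane, via secondary triflate 19 (not isolated)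
Conditions: Tf2O, pyridine, CH2Cl2, −78 to −30 °C; then Bu4NBr (3 equiv), toluene, −30 °C to rt
Reagents that add atoms: tetrabutylammonium bromide CCCC[N+](CCCC)(CCCC)CCCC.[Br-]
Why: SN2 displacement of the axial secondary triflate by bromide from the equatorial direction should invert C2 and give the equatorial bromide cis to both the silyloxy group and the C4 substituent (the syn-bromohydrin array), the silyl ether suppressing epoxide formation.

Step 12
Reactants: 20 {[(1R,2S,4S)-2-bromo-1-methyl-4-(prop-1-en-2-yl)cyclohexyl]oxy}trimethylsilane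
Product: 22 1-{(1S,3S,4R)-3-bromo-4-methyl-4-[(trimethylsilyl)oxy]cyclohexyl}ethan-1-one, via ozonide 21 (not isolated)
Conditions: O3, CH2Cl2, −78 °C; then PPh3, −78 °C to rt
Reagents that add atoms: ozone [O-][O+]=O
Why: Ozonolysis cleaves the only alkene, the 1,1-disubstituted isopropenyl group, to the methyl ketone, the silyl ether and the secondary bromide being inert under the reductive PPh3 work-up.

Step 13
Reactants: 22 1-{(1S,3S,4R)-3-bromo-4-methyl-4-[(trimethylsilyl)oxy]cyclohexyl}ethan-1-one; 23 bis(4,4,5,5-tetramethyl-1,3,2-dioxaborolan-2-yl)methane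
Product: 24 {[(1R,2S,4S)-2-bromo-1-methyl-4-[(E)-1-(4,4,5,5-tetramethyl-1,3,2-dioxaborolan-2-yl)prop-1-en-2-yl]cyclohexyl]oxy}trimethylsilane
Conditions: lithium 2,2,6,6-tetramethylpiperidide, 23, THF, 0 °C; then 22, −78 °C to rt
Reagents that add atoms: none
Why: Boron–Wittig olefination, in which the lithiated gem-diboronate adds to the ketone and syn-eliminates a B–O unit with the remaining boryl group ending trans to the larger cyclohexyl substituent, should give the (E)-trisubstituted alkenylboronate.

Step 14
Reactants: 13 (3S,6R)-3-bromo-6-[(E)-2-iodoethenyl]-2,2,6-trimethyloxane; 24 the (E)-alkenylboronate of step 13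
Product: 26 (1R,2S,4S)-2-bromo-4-{(2E,4E)-5-[(2R,5S)-5-bromo-2,6,6-trimethyloxan-2-yl]penta-2,4-dien-2-yl}-1-methylcyclohexan-1-ol, via silyl ether 25 (not isolated)
Conditions: PdCl2(dppf) (5 mol%), K3PO4 (3 equiv), THF/H2O 5:1, 45 °C; then MeOH, rt
Reagents that add atoms: none
Why: Suzuki–Miyaura coupling of an alkenyl iodide with an alkenylboronate proceeds with retention at both double bonds to give the (E,E)-diene, zerovalent palladium leaving the two secondary alkyl bromides alone, and the basic methanol added afterwards should remove the tertiary trimethylsilyl ether.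

Compound list
1 | 4-(trimethylsilyl)but-3-yn-2-one | CC(=O)C#C[Si](C)(C)C | starting material
2 | allyldiisopropoxyborane | C=CCB(OC(C)C)OC(C)C | starting material
3 | (R)-3-methyl-1-(trimethylsilyl)hex-5-en-1-yn-3-ol | C[Si](C)(C)C#C[C@@](O)(C)CC=C | intermediate
4 | but-3-en-2-ol (racemic) | CC(O)C=C | starting material
5 | but-3-en-2-yl methyl carbonate (racemic) | COC(=O)OC(C)C=C | intermediate
6 | {(3R)-3-[(but-3-en-2-yl)oxy]-3-methylhex-5-en-1-yn-1-yl}trimethylsilane, both epimers at the O-bound methine | C[Si](C)(C)C#C[C@@](OC(C)C=C)(C)CC=C | intermediate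
7 | {[(2R)-2,6-dimethyl-3,6-dihydro-2H-pyran-2-yl]ethynyl}trimethylsilane, both C6 epimers | C[Si](C)(C)C#C[C@@]1(C)CC=CC(C)O1 | intermediate
8 | {[(2R)-2,6-dimethyl-3,4-dihydro-2H-pyran-2-yl]ethynyl}trimethylsilane | C[Si](C)(C)C#C[C@@]1(C)CCC=C(C)O1 | intermediate
9 | {[(2R,5S,6S)-5-bromo-6-methoxy-2,6-dimethyloxan-2-yl]ethynyl}trimethylsilane | C[Si](C)(C)C#C[C@@]1(C)CC[C@H](Br)[C@@](C)(OC)O1 | intermediate
10 | {[(2R,5S)-5-bromo-2,6,6-trimethyloxan-2-yl]ethynyl}trimethylsilane | C[Si](C)(C)C#C[C@@]1(C)CC[C@H](Br)C(C)(C)O1 | intermediate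
11 | (3S,6R)-3-bromo-6-ethynyl-2,2,6-trimethyloxane | C#C[C@@]1(C)CC[C@H](Br)C(C)(C)O1 | intermediate
12 | chloro{(E)-2-[(2R,5S)-5-bromo-2,6,6-trimethyloxan-2-yl]ethenyl}zirconocene | Cl[Zr](/C=C/[C@@]1(C)CC[C@H](Br)C(C)(C)O1)(C1C=CC=C1)C1C=CC=C1 | intermediate
13 | (3S,6R)-3-bromo-6-[(E)-2-iodoethenyl]-2,2,6-trimethyloxane | I/C=C/[C@@]1(C)CC[C@H](Br)C(C)(C)O1 | intermediate
14 | (S)-(−)-limonene | CC(=C)[C@H]1CCC(C)=CC1 | starting material
15 | (4S)-limonene 1,2-oxide, both epoxide epimers | CC(=C)[C@H]1CCC2(C)OC2C1 | intermediate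
16 | (1R,2R,4S)-1-methyl-4-(prop-1-en-2-yl)cyclohexane-1,2-diol | CC(=C)[C@H]1CC[C@@](C)(O)[C@H](O)C1 | intermediate
17 | bis(trimethylsilyl) ether of diol 16 | CC(=C)[C@H]1CC[C@@](C)(O[Si](C)(C)C)[C@H](O[Si](C)(C)C)C1 | intermediate
18 | (1R,2R,5S)-2-methyl-5-(prop-1-en-2-yl)-2-[(trimethylsilyl)oxy]cyclohexan-1-ol | CC(=C)[C@H]1CC[C@@](C)(O[Si](C)(C)C)[C@H](O)C1 | intermediate
19 | (1R,2R,5S)-2-methyl-5-(prop-1-en-2-yl)-2-[(trimethylsilyl)oxy]cyclohexyl trifluoromethanesulfonate | CC(=C)[C@H]1CC[C@@](C)(O[Si](C)(C)C)[C@H](OS(=O)(=O)C(F)(F)F)C1 | intermediate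
20 | {[(1R,2S,4S)-2-bromo-1-methyl-4-(prop-1-en-2-yl)cyclohexyl]oxy}trimethylsilane | CC(=C)[C@H]1CC[C@@](C)(O[Si](C)(C)C)[C@@H](Br)C1 | intermediate
21 | 3-methyl-3-{(1S,3S,4R)-3-bromo-4-methyl-4-[(trimethylsilyl)oxy]cyclohexyl}-1,2,4-trioxolane | CC1(OCOO1)[C@H]2CC[C@@](C)(O[Si](C)(C)C)[C@@H](Br)C2 | intermediate
22 | 1-{(1S,3S,4R)-3-bromo-4-methyl-4-[(trimethylsilyl)oxy]cyclohexyl}ethan-1-one | CC(=O)[C@H]1CC[C@@](C)(O[Si](C)(C)C)[C@@H](Br)C1 | intermediate
23 | bis(4,4,5,5-tetramethyl-1,3,2-dioxaborolan-2-yl)methane | CC1(C)OB(CB2OC(C)(C)C(C)(C)O2)OC1(C)C | starting material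
24 | {[(1R,2S,4S)-2-bromo-1-methyl-4-[(E)-1-(4,4,5,5-tetramethyl-1,3,2-dioxaborolan-2-yl)prop-1-en-2-yl]cyclohexyl]oxy}trimethylsilane | C/C(=C\B1OC(C)(C)C(C)(C)O1)[C@H]2CC[C@@](C)(O[Si](C)(C)C)[C@@H](Br)C2 | intermediate
25 | trimethylsilyl ether of 26 at the tertiary hydroxyl | C/C(=C\C=C\[C@@]1(C)CC[C@H](Br)C(C)(C)O1)[C@H]2CC[C@@](C)(O[Si](C)(C)C)[C@@H](Br)C2 | intermediate
26 | (1R,2S,4S)-2-bromo-4-{(2E,4E)-5-[(2R,5S)-5-bromo-2,6,6-trimethyloxan-2-yl]penta-2,4-dien-2-yl}-1-methylcyclohexan-1-ol | C/C(=C\C=C\[C@@]1(C)CC[C@H](Br)C(C)(C)O1)[C@H]1CC[C@@](C)(O)[C@@H](Br)C1 | target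

Total step count: 14. Longest linear sequence: 8 steps (1, 3, 4, 5, 6, 7, 8, 14).

Steps most likely to fail

Step 11. Bromide must attack a secondary carbon whose neighbour is fully substituted, so substitution is slow and may be overtaken by E2 loss of triflate towards C3 or by participation of the silyloxy oxygen, which would give the epoxide and then the wrong bromohydrin. The fallback sets out from diol 16 and returns at ketone 22, ties both oxygens into a ring so that no epoxide can form, and uses a far more reactive electrophile. Ozonolysis (O3, then PPh3) first gives 1-[(1S,3R,4R)-3,4-dihydroxy-4-methylcyclohexyl]ethan-1-one F1. SOCl2 and Et3N close the trans-fused cyclic sulfite F2, which RuCl3 (cat.) with NaIO4 oxidises to the cyclic sulfate F3. LiBr in THF opens F3 at the secondary carbon with inversion to the bromo hydrogensulfate F4 (as its lithium salt). Catalytic H2SO4 with a little water in THF cleaves the sulfate ester to the syn-bromohydrin ketone F5, and N-(trimethylsilyl)imidazole silylates the tertiary hydroxyl to give 22.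

Step 3. The tertiary propargylic copper alkoxide may be too hindered to intercept the rhodium allyl, so that the carbonate is consumed unproductively or the linear crotyl ether forms. The fallback sets out from 3, returns at enol ether 8 and still closes the ring through the same C3=C4 bond, but by way of an ester. n-BuLi then acryloyl chloride gives (3R)-3-methyl-1-(trimethylsilyl)hex-5-en-1-yn-3-yl prop-2-enoate F6. Second-generation Grubbs catalyst closes it to (6R)-6-methyl-6-[(trimethylsilyl)ethynyl]-5,6-dihydro-2H-pyran-2-one F7. Conjugate reduction with LiBH(s-Bu)3 and trapping of the lactone enolate with (PhO)2P(O)Cl gives the ketene acetal phosphate F8. MeMgBr with Fe(acac)3 (cat.) replaces the phosphate by methyl and gives 8.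

Step 5. Facial selectivity in the kinetic bromination may be poor if the half-chair is less biased than assumed, giving the C3 epimer as well.

Further compounds
F1 | step 11 | 1-[(1S,3R,4R)-3,4-dihydroxy-4-methylcyclohexyl]ethan-1-one | CC(=O)[C@H]1CC[C@@](C)(O)[C@H](O)C1
F2 | step 11 | trans-fused cyclic sulfite of F1 | CC(=O)[C@H]1CC[C@@]2(C)OS(=O)O[C@@H]2C1
F3 | step 11 | trans-fused cyclic sulfate of F1 | CC(=O)[C@H]1CC[C@@]2(C)OS(=O)(=O)O[C@@H]2C1
F4 | step 11 | (1R,2S,4S)-4-acetyl-2-bromo-1-methylcyclohexyl hydrogen sulfate | CC(=O)[C@H]1CC[C@@](C)(OS(=O)(=O)O)[C@@H](Br)C1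
F5 | step 11 | 1-[(1S,3S,4R)-3-bromo-4-hydroxy-4-methylcyclohexyl]ethan-1-one | CC(=O)[C@H]1CC[C@@](C)(O)[C@@H](Br)C1
F6 | step 3 | (3R)-3-methyl-1-(trimethylsilyl)hex-5-en-1-yn-3-yl prop-2-enoate | C[Si](C)(C)C#C[C@@](OC(=O)C=C)(C)CC=C
F7 | step 3 | (6R)-6-methyl-6-[(trimethylsilyl)ethynyl]-5,6-dihydro-2H-pyran-2-one | C[Si](C)(C)C#C[C@@]1(C)CC=CC(=O)O1
F8 | step 3 | (2R)-2-methyl-2-[(trimethylsilyl)ethynyl]-3,4-dihydro-2H-pyran-6-yl diphenyl phosphate | C[Si](C)(C)C#C[C@@]1(C)CCC=C(OP(=O)(Oc2ccccc2)Oc2ccccc2)O1
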